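Atom labels follow abietane numbering: ring B is C5–C10, ring C is C8, C9 and C11–C14, C1–C3 form the propanoate arm on C10, and C4 is the central carbon of the isopropenyl group on C5.

## Analysis of the target

Target 22 is a 3,4-seco-abietane: ring A is absent, and its remains sit on ring B as an isopropenyl group on C5 and, on the quaternary C10, a methyl group and a methyl propanoate arm. Ring B shares the C8=C9 double bond with ring C, a fully substituted 2-hydroxy-1,4-benzoquinone with carbonyls at C11 and C14, hydroxyl at C12 and isopropyl at C13; a further ketone at C7 makes C8=C9 the centre of an ene-trione. The only stereocentres are the neighbours C5 (S) and C10 (S), with the propanoate arm trans to isopropenyl; C10 is quaternary and C5 is β to the C7 ketone, so neither can epimerise once set. The sensitive groups are the isopropenyl group (strong acid, electrophilic oxidants, boranes), the methyl ester (hydroxide), the hydroxyquinone (a vinylogous acid that alkaline peroxide degrades) and the electron-poor C8=C9 bond (nucleophiles). The difficulty is a hexasubstituted ring C carrying four different groups in fixed order beside a quaternary carbon, together with oxidation at C7, C11, C12 and C14 in the presence of an oxidisable alkene. The strategy rests on ring C itself: C11 and C14 are para oxygens, the isopropyl group on C13 is next to the C14 oxygen, and C12 can be carried as C–H and hydroxylated last. That is the pattern obtained when a carbene carbon on C9, a terminal alkyne and one carbonyl ligand are joined on zerovalent chromium, so ring C can be made in one step from a ring-B alkenyl carbene that already holds C5 and C10.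

## Retrosynthetic reasoning

**22 to 20 (through 21).** The C12–O bond is cut first. The hydroxyquinone is the most fragile function and C12–H is the only unsubstituted quinone carbon of 20, so a nucleophilic oxidant has one accessible site. Forward, C12=C13 is epoxidised to 21 and the epoxide is opened by base through loss of the C12 hydrogen. The gain is that ring C needs only hydrogen at C12 before this point.

**20 to 19.** The C11 and C14 carbonyls are traced back to the para-dimethoxyarene 19. The arene carries the oxidation level of ring C safely through the borane and chromium-oxidant steps, and the forward reaction is an oxidative demethylation confined to that unit.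

**19 to 18.** The C7 carbonyl is removed. C7 is the only benzylic methylene of 18 and is activated by the electron-rich ring. The oxidation is placed before quinone formation, since a quinone would not survive it, and after the hydroboration, since a ketone would not survive that.

**18 to 14 (through 17, 16 and 15).** The ester arm is traced back to an allyl group with the same three carbons. Allyl can be attached to C10 as an electrophile and passes through the organolithium and chromium steps unchanged. The forward sequence must hydroborate the monosubstituted alkene and leave the isopropenyl group.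

**14 to 13 to 10 + 11.** This is the central disconnection. The bonds C11–C12, C13–C14 and C8–C14 are cut, which opens ring C into carbene complex 10 (C11 as the methoxycarbene carbon on C9), alkyne 11 (C12, C13 and the isopropyl group) and one carbonyl ligand of 10 (C14). These cuts reduce ring C to a commercial alkyne and a one-carbon unit, keep both stereocentres in a monocyclic fragment, and give the para oxygens already differentiated as methoxy and hydroxyl. A cycloaddition across other ring-C bonds would need a tetrasubstituted diene beside the quaternary carbon. The forward reaction must place isopropyl away from the carbene carbon and tolerate two isolated alkenes.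

**10 to 6 to 5 (with 7, through 8 and 9).** The C9–C11 bond is cut between alkenyllithium 8 and a carbonyl ligand of 7. Alkenyllithium 8 comes from hydrazone 6 of ketone 5, and the regiochemistry is fixed because only C8 carries α-hydrogens.

**5 to 1 + 2 + 3 (through 4).** The C4–C5 and C1–C10 bonds are cut. Conjugate addition of 2 to enone 1 sets C5 under catalyst control, and allylation of enolate 4 with 3 sets C10 under substrate control, anti to the new isopropenyl group.

## Alternatives that were turned down

**Alternative 1:** The cuts are C4–C5 and C1–C10, and the organising step is the copper-catalysed asymmetric 1,4-addition of an isopropenyl Grignard reagent to the enone with allylation of the enolate in the same flask, giving A1 ((2S,3S)-2-allyl-2-methyl-3-(prop-1-en-2-yl)cyclohexan-1-one, the same structure as 5).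
- For it: both stereocentres come from an achiral commercial enone in one operation, and the trans relationship follows from anti alkylation.
- Against it: as the core of a plan it solves only the stereochemical problem. Seven carbons of ring C, three ring-C oxygens and the C7 ketone would still have to be added to A1 by stepwise enolate and carbonyl chemistry at a neopentyl ketone, with a separate operation for each ring-C substituent.
- Comparison: on stereocontrol it is as strong as the chosen strategy, which uses the same reaction as its opening step. The chosen strategy adds a one-step, regiodefined assembly of ring C.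

**Alternative 2:** The cuts are C9–C10 and C5–C6, so ring B is made by a [4+2] cycloaddition of aminosiloxydiene A4 with the formyl-activated dienophile A3 (ethyl (E)-3-methyl-4-oxobut-2-enoate) under the chiral Lewis acid (salen)CrSbF6 of trivalent chromium; acidic work-up then gives enone A2 (ethyl 2-formyl-2-methyl-5-oxocyclohex-3-ene-1-carboxylate, formyl trans to ester).
- For it: the C7 oxygen arrives as the enone carbonyl, so no late benzylic oxidation is needed. On this point it is stronger than the chosen route. The trans relationship of the C5 and C10 substituents is inherited from the E alkene of A3.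
- Against it: A2 holds neither the isopropenyl carbons, nor the full propanoate arm, nor any atom of ring C. Ester, aldehyde and enone must be told apart to build the first two, and ring C must then be annulated onto C8=C9 with C9 flanked by the quaternary carbon. The face selectivity of a trisubstituted, doubly activated dienophile is less secure than for simple 2-substituted acroleins.
- Comparison: the chosen route is clearly shorter and closes ring C in one step. It pays for this with a late oxidation at C7.

**Alternative 3:** The cuts are C9–C11 and C8–C14. A ring-B alkenyllithium adds to the squarate-derived dione A7 (3-isopropoxy-4-isopropylcyclobut-3-ene-1,2-dione) to give carbinol A6, and heating opens the four-membered ring to a dienylketene that closes onto C8 to give hydroquinone A5 (12-isopropyl ether, C7 dioxolane, C3 silyl ether).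
- For it: ring C arrives with all three oxygens, including C12, so no late hydroxylation is needed. On this point it is stronger. The regiochemistry is fixed by the substitution of A7 and no metal is involved.
- Against it: A5 presupposes a ring-B alkenyllithium carrying a C7 ketal, a β-acyl vinyl anion equivalent that cannot be reached from a simple enone by conjugate addition and a Shapiro reaction. A7 has to be prepared, three protecting groups are carried, and the isopropyl ether must be cleaved at the end beside the isopropenyl group.
- Comparison: the chosen route draws ring C from a commercial alkyne and Cr(CO)6 and reaches its precursor in three steps, at the price of oxidising C7 and C12 late. The squarate expansion is kept as the reserve for ring C.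

Key step: step 4

Assumption: the antipode of the chiral ligand in step 1 is the one that gives the (3S) enolate 4; the sense of induction for an alkenyl Grignard reagent on a 2-substituted enone has to be confirmed on the first batch.
Assumption: epoxide 21 is expected as a mixture of the two cis diastereomers at C12/C13 and is written without configuration there, since both converge in step 12.

## Route

**Step 1**
Reactants: 1 2-methylcyclohex-2-en-1-one; 2 isopropenylmagnesium bromide; 3 allyl bromide
Product: 5 (2S,3S)-2-allyl-2-methyl-3-(prop-1-en-2-yl)cyclohexan-1-one, via magnesium enolate 4 (not isolated)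
Conditions: Cu(OTf)2 (3 mol %), chiral imidazolinium salt (N-heterocyclic carbene precursor, 4 mol %), Et2O, −30 °C, slow addition of 2; then 3 (3 equiv), DMPU, −30 °C → rt
Reagents that add atoms: none
Why: Copper-catalysed asymmetric conjugate addition followed by enolate alkylation (three-component coupling); the ligand on copper selects the face of 1 and sets C5. The tetrasubstituted magnesium enolate 4 is allylated anti to the neighbouring isopropenyl group, which sets C10 with allyl trans to isopropenyl.

**Step 2**
Reactants: 5 (2S,3S)-2-allyl-2-methyl-3-(prop-1-en-2-yl)cyclohexan-1-one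
Product: 6 2,4,6-triisopropylbenzenesulfonylhydrazone of 5
Conditions: 2,4,6-(i-Pr)3C6H2SO2NHNH2, conc. HCl (cat.), THF, rt
Reagents that add atoms: 2,4,6-triisopropylbenzenesulfonohydrazide, CC(C)c1cc(C(C)C)c(S(=O)(=O)NN)c(C(C)C)c1
Why: Acid-catalysed hydrazone formation, known for α-quaternary cyclohexanones; the sulfonamide nitrogen is expected anti to the quaternary carbon, the geometry the next step needs. No stereocentre is touched.

**Step 3**
Reactants: 6 2,4,6-triisopropylbenzenesulfonylhydrazone of 5; 7 hexacarbonylchromium Cr(CO)6
Product: 10 pentacarbonyl{methoxy[(5S,6S)-6-allyl-6-methyl-5-(prop-1-en-2-yl)cyclohex-1-en-1-yl]methylidene}chromium, via alkenyllithium 8 (not isolated), via lithium acylchromate 9 (not isolated)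
Conditions: n-BuLi (2.2 equiv), THF, −78 → 0 °C; Cr(CO)6, THF, 0 °C → rt; Me3OBF4, CH2Cl2, 0 °C
Reagents that add atoms: trimethyloxonium tetrafluoroborate, C[O+](C)C.F[B-](F)(F)F
Why: Shapiro reaction followed by the Fischer carbene synthesis. Only C8 has α-hydrogens, so loss of sulfinate and N2 from the dianion gives 8 with lithium on C9; 8 adds to a carbonyl ligand of 7 to give 9, and the oxonium salt methylates the acyl oxygen.

**Step 4**
Reactants: 10 pentacarbonyl{methoxy[(5S,6S)-6-allyl-6-methyl-5-(prop-1-en-2-yl)cyclohex-1-en-1-yl]methylidene}chromium; 11 3-methylbut-1-yne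
Product: 13 (5S,6S)-5-allyl-4-methoxy-5-methyl-2-(propan-2-yl)-6-(prop-1-en-2-yl)-5,6,7,8-tetrahydronaphthalen-1-ol, via tricarbonylchromium arene complex 12 (not isolated)
Conditions: 11 (2 equiv), THF, 50 °C, sealed tube, Ar; then air, Et2O, rt
Reagents that add atoms: none
Why: Dötz benzannulation of an alkenyl(methoxy)carbene complex of zerovalent chromium with a terminal alkyne, a reaction type established for cyclohexenyl carbene complexes. Thermal loss of one cis carbonyl ligand from 10 opens a site for 11, which inserts into the Cr=C bond so that its unsubstituted carbon bonds to the carbene carbon (C11–C12) and the isopropyl-bearing carbon becomes the new carbene carbon C13. Migration of a carbonyl ligand to C13 gives the chromium-bound dienylketene (C13–C14), and ring C closes by 6π electrocyclisation of this ketene onto the ring-B alkene carbon C8 (C8–C14), followed by tautomerisation of the C8–H cyclohexadienone to the phenol. The product leaves as the Cr(CO)3 complex 12, from which air releases 13. No stereocentre is formed, and C5 and C10 are not touched under the neutral conditions. The selectivity needed is regiochemical: isopropyl must end on C13 beside the CO-derived C14, and the size difference between hydrogen and isopropyl secures this because the larger group avoids the carbene substituent and the cis carbonyl ligands during insertion. The two isolated alkenes are unactivated and are expected to stay out of the reaction at 50 °C.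

**Step 5**
Reactants: 13 (5S,6S)-5-allyl-4-methoxy-5-methyl-2-(propan-2-yl)-6-(prop-1-en-2-yl)-5,6,7,8-tetrahydronaphthalen-1-ol
Product: 14 (5S,6S)-5-allyl-1,4-dimethoxy-5-methyl-2-(propan-2-yl)-6-(prop-1-en-2-yl)-5,6,7,8-tetrahydronaphthalene
Conditions: NaH, MeI, DMF, 0 °C → rt
Reagents that add atoms: methyl iodide, CI
Why: Williamson ether synthesis on the hindered phenoxide; the ether protects the oxidisable 4-methoxyphenol through the following borane and oxidation steps.

**Step 6**
Reactants: 14 (5S,6S)-5-allyl-1,4-dimethoxy-5-methyl-2-(propan-2-yl)-6-(prop-1-en-2-yl)-5,6,7,8-tetrahydronaphthalene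
Product: 16 3-[(1S,2S)-5,8-dimethoxy-1-methyl-6-(propan-2-yl)-2-(prop-1-en-2-yl)-1,2,3,4-tetrahydronaphthalen-1-yl]propan-1-ol, via trialkylborane 15 (not isolated)
Conditions: disiamylborane (from BH3·SMe2 and 2-methylbut-2-ene), THF, 0 °C; then NaOH, H2O2, 0 °C → rt
Reagents that add atoms: hydrogen peroxide, OO; disiamylborane, CC(C)C(C)BC(C)C(C)C (boron of 15 only)
Why: Hydroboration–oxidation; the bulky dialkylborane adds anti-Markovnikov to the monosubstituted allyl alkene much faster than to the 1,1-disubstituted isopropenyl group, which is further shielded by the quaternary C10. Oxidation of the C–B bond gives the primary alcohol.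

**Step 7**
Reactants: 16 3-[(1S,2S)-5,8-dimethoxy-1-methyl-6-(propan-2-yl)-2-(prop-1-en-2-yl)-1,2,3,4-tetrahydronaphthalen-1-yl]propan-1-ol
Product: 17 3-[(1S,2S)-5,8-dimethoxy-1-methyl-6-(propan-2-yl)-2-(prop-1-en-2-yl)-1,2,3,4-tetrahydronaphthalen-1-yl]propanoic acid
Conditions: TEMPO (cat.), PhI(OAc)2, MeCN/H2O, rt
Reagents that add atoms: water, O
Why: Nitroxyl-catalysed oxidation of a primary alcohol through the aldehyde hydrate to the acid; the near-neutral conditions should leave the isopropenyl group and the dimethoxyarene alone.

**Step 8**
Reactants: 17 3-[(1S,2S)-5,8-dimethoxy-1-methyl-6-(propan-2-yl)-2-(prop-1-en-2-yl)-1,2,3,4-tetrahydronaphthalen-1-yl]propanoic acid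
Product: 18 methyl 3-[(1S,2S)-5,8-dimethoxy-1-methyl-6-(propan-2-yl)-2-(prop-1-en-2-yl)-1,2,3,4-tetrahydronaphthalen-1-yl]propanoate
Conditions: MeI, K2CO3, DMF, rt
Reagents that add atoms: methyl iodide, CI
Why: SN2 alkylation of the carboxylate; no other acidic site is present.

**Step 9**
Reactants: 18 methyl 3-[(1S,2S)-5,8-dimethoxy-1-methyl-6-(propan-2-yl)-2-(prop-1-en-2-yl)-1,2,3,4-tetrahydronaphthalen-1-yl]propanoate
Product: 19 methyl 3-[(1S,2S)-5,8-dimethoxy-1-methyl-4-oxo-6-(propan-2-yl)-2-(prop-1-en-2-yl)-1,2,3,4-tetrahydronaphthalen-1-yl]propanoate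
Conditions: CrO3, 3,5-dimethylpyrazole, CH2Cl2, −20 °C
Reagents that add atoms: chromium trioxide, O=[Cr](=O)=O
Why: Benzylic oxidation by the chromium trioxide–dimethylpyrazole complex; C7 is the only benzylic methylene and is activated by the electron-rich ring. The isopropyl methine lies in the ring plane between C12–H and the C14 methoxy group and is poorly aligned for abstraction, and the isopropenyl group has no allylic methylene, the site this reagent normally attacks in alkenes.

**Step 10**
Reactants: 19 methyl 3-[(1S,2S)-5,8-dimethoxy-1-methyl-4-oxo-6-(propan-2-yl)-2-(prop-1-en-2-yl)-1,2,3,4-tetrahydronaphthalen-1-yl]propanoate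
Product: 20 methyl 3-[(1S,2S)-1-methyl-4,5,8-trioxo-6-(propan-2-yl)-2-(prop-1-en-2-yl)-1,2,3,4,5,8-hexahydronaphthalen-1-yl]propanoate
Conditions: (NH4)2Ce(NO3)6, MeCN/H2O, 0 °C
Reagents that add atoms: water, O
Why: Oxidative demethylation of a hydroquinone dimethyl ether by tetravalent cerium; two one-electron oxidations with addition of water at C11 and C14 and loss of methanol give the para-quinone. The aryl ketone raises the oxidation potential but leaves the para-dimethoxy unit as the only oxidisable site.

**Step 11**
Reactants: 20 methyl 3-[(1S,2S)-1-methyl-4,5,8-trioxo-6-(propan-2-yl)-2-(prop-1-en-2-yl)-1,2,3,4,5,8-hexahydronaphthalen-1-yl]propanoate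
Product: 21 C12,C13-epoxide of 20 (oxirane across the quinone carbons that bear hydrogen and isopropyl; both cis diastereomers)
Conditions: 30% H2O2, Na2CO3, THF/H2O, 0 °C
Reagents that add atoms: hydrogen peroxide, OO
Why: Weitz–Scheffer nucleophilic epoxidation; hydroperoxide adds to the only unsubstituted enone β-carbon, C12, and the enolate closes on oxygen, while C8=C9 is tetrasubstituted and blocked by C10. The two new centres form as a cis pair on either face and are erased in step 12.

**Step 12**
Reactants: 21 C12,C13-epoxide of 20
Product: 22 methyl 3-[(1S,2S)-7-hydroxy-1-methyl-4,5,8-trioxo-6-(propan-2-yl)-2-(prop-1-en-2-yl)-1,2,3,4,5,8-hexahydronaphthalen-1-yl]propanoate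
Conditions: DBU (1.1 equiv), CH2Cl2, 0 °C → rt; cold aqueous NaH2PO4
Reagents that add atoms: none
Why: Base-induced isomerisation of an α,β-epoxy ketone that bears an α-hydrogen; removal of C12–H and β-elimination of the C13–O bond give the anion of the 2-hydroxyquinone, a vinylogous carboxylate whose formation drives the reaction. The non-nucleophilic base spares the methyl ester, no acid reaches the isopropenyl group, and C5 and C10 are untouched.

## Compound list

1 | 2-methylcyclohex-2-en-1-one | CC1=CCCCC1=O | starting material
2 | isopropenylmagnesium bromide | C=C(C)[Mg]Br | starting material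
3 | allyl bromide | C=CCBr | starting material
4 | bromomagnesium (3S)-2-methyl-3-(prop-1-en-2-yl)cyclohex-1-en-1-olate | C=C(C)[C@@H]1CCCC(O[Mg]Br)=C1C | intermediate (not isolated)
5 | (2S,3S)-2-allyl-2-methyl-3-(prop-1-en-2-yl)cyclohexan-1-one | C=C(C)[C@@H]1CCCC(=O)[C@@]1(C)CC=C | intermediate
6 | 2,4,6-triisopropylbenzenesulfonylhydrazone of 5 | C=C(C)[C@@H]1CCCC(=NNS(=O)(=O)c2c(C(C)C)cc(C(C)C)cc2C(C)C)[C@@]1(C)CC=C | intermediate
7 | hexacarbonylchromium Cr(CO)6 | O=C=[Cr](=C=O)(=C=O)(=C=O)(=C=O)=C=O | starting material
8 | [(5S,6S)-6-allyl-6-methyl-5-(prop-1-en-2-yl)cyclohex-1-en-1-yl]lithium | C=C(C)[C@@H]1CCC=C([Li])[C@@]1(C)CC=C | intermediate (not isolated)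
9 | lithium pentacarbonyl(acyl)chromate from 8 and 7 | C=C(C)[C@@H]1CCC=C(C(O[Li])=[Cr](=C=O)(=C=O)(=C=O)(=C=O)=C=O)[C@@]1(C)CC=C | intermediate (not isolated)
10 | pentacarbonyl{methoxy[(5S,6S)-6-allyl-6-methyl-5-(prop-1-en-2-yl)cyclohex-1-en-1-yl]methylidene}chromium | C=C(C)[C@@H]1CCC=C(C(OC)=[Cr](=C=O)(=C=O)(=C=O)(=C=O)=C=O)[C@@]1(C)CC=C | intermediate
11 | 3-methylbut-1-yne | CC(C)C#C | starting material
12 | tricarbonyl(η6-arene)chromium complex of 13 (ring C bound to Cr(CO)3; written as two parts) | C=C(C)[C@@H]1CCc2c(O)c(C(C)C)cc(OC)c2[C@@]1(C)CC=C.O=C=[Cr](=C=O)=C=O | intermediate (not isolated)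
13 | (5S,6S)-5-allyl-4-methoxy-5-methyl-2-(propan-2-yl)-6-(prop-1-en-2-yl)-5,6,7,8-tetrahydronaphthalen-1-ol | C=C(C)[C@@H]1CCc2c(O)c(C(C)C)cc(OC)c2[C@@]1(C)CC=C | intermediate
14 | (5S,6S)-5-allyl-1,4-dimethoxy-5-methyl-2-(propan-2-yl)-6-(prop-1-en-2-yl)-5,6,7,8-tetrahydronaphthalene | C=C(C)[C@@H]1CCc2c(OC)c(C(C)C)cc(OC)c2[C@@]1(C)CC=C | intermediate
15 | bis(3-methylbutan-2-yl)borane adduct at the terminal carbon of the allyl group of 14 | C=C(C)[C@@H]1CCc2c(OC)c(C(C)C)cc(OC)c2[C@@]1(C)CCCB(C(C)C(C)C)C(C)C(C)C | intermediate (not isolated)
16 | 3-[(1S,2S)-5,8-dimethoxy-1-methyl-6-(propan-2-yl)-2-(prop-1-en-2-yl)-1,2,3,4-tetrahydronaphthalen-1-yl]propan-1-ol | C=C(C)[C@@H]1CCc2c(OC)c(C(C)C)cc(OC)c2[C@@]1(C)CCCO | intermediate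
17 | 3-[(1S,2S)-5,8-dimethoxy-1-methyl-6-(propan-2-yl)-2-(prop-1-en-2-yl)-1,2,3,4-tetrahydronaphthalen-1-yl]propanoic acid | C=C(C)[C@@H]1CCc2c(OC)c(C(C)C)cc(OC)c2[C@@]1(C)CCC(=O)O | intermediate
18 | methyl ester of 17 | C=C(C)[C@@H]1CCc2c(OC)c(C(C)C)cc(OC)c2[C@@]1(C)CCC(=O)OC | intermediate
19 | methyl 3-[(1S,2S)-5,8-dimethoxy-1-methyl-4-oxo-6-(propan-2-yl)-2-(prop-1-en-2-yl)-1,2,3,4-tetrahydronaphthalen-1-yl]propanoate | C=C(C)[C@@H]1CC(=O)c2c(OC)c(C(C)C)cc(OC)c2[C@@]1(C)CCC(=O)OC | intermediate
20 | methyl 3-[(1S,2S)-1-methyl-4,5,8-trioxo-6-(propan-2-yl)-2-(prop-1-en-2-yl)-1,2,3,4,5,8-hexahydronaphthalen-1-yl]propanoate | C=C(C)[C@@H]1CC(=O)C2=C(C(=O)C=C(C(C)C)C2=O)[C@@]1(C)CCC(=O)OC | intermediate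
21 | C12,C13-epoxide of 20 (both cis diastereomers) | C=C(C)[C@@H]1CC(=O)C2=C(C(=O)C3OC3(C(C)C)C2=O)[C@@]1(C)CCC(=O)OC | intermediate
22 | methyl 3-[(1S,2S)-7-hydroxy-1-methyl-4,5,8-trioxo-6-(propan-2-yl)-2-(prop-1-en-2-yl)-1,2,3,4,5,8-hexahydronaphthalen-1-yl]propanoate | C=C(C)[C@@H]1CC(=O)C2=C(C(=O)C(O)=C(C(C)C)C2=O)[C@@]1(C)CCC(=O)OC | target

## Step count and least certain steps

Total: 12 steps. Longest linear sequence: 12 steps (1 to 22); all other components are commercial.

**Step 4 (key step).**
- What may go wrong: the carbene carbon sits beside the quaternary C10, so carbonyl insertion and electrocyclisation may be slowed. The vinylcarbene intermediate could then close without CO to a five-membered ring, form a cyclobutenone or consume a second alkyne. Reversible coordination of the allyl group to chromium after CO loss may also retard alkyne uptake, and the electron-rich phenol may be oxidised during demetalation.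
- Fallback: ring C is built without chromium by thermal ring expansion of a 4-alkenyl-4-hydroxycyclobutenone. It sets out from hydrazone 6 and comes back to the route at 22.
  - Alkenyllithium 8, generated as in step 3, is added at −78 °C in THF to 3-isopropoxy-4-isopropylcyclobut-3-ene-1,2-dione F1 (available from diisopropyl squarate). Attack is expected at the carbonyl next to the alkoxy-bearing carbon and gives 4-hydroxycyclobutenone F2.
  - Heating F2 in toluene at 110 °C opens it to the dienylketene, which closes onto C8 and tautomerises to hydroquinone 12-isopropyl ether F3.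
  - Double O-methylation (Me2SO4, K2CO3, acetone, a little Na2S2O4) gives trialkoxyarene F4.
  - The operations of steps 6 to 10 then follow unchanged: trialkylborane F5, primary alcohol F6, carboxylic acid F7, methyl ester F8, C7 ketone F9 and 12-isopropoxyquinone F10.
  - BCl3 in CH2Cl2 at −78 °C removes the isopropyl group and gives 22. Steps 11 and 12 are not needed on this path.

**Step 1.**
- What may go wrong: poor facial selectivity in the transfer of an sp2 Grignard reagent, through uncatalysed background addition or competing 1,2-addition, and incomplete C-allylation of the hindered magnesium enolate.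
- Fallback: the stereocentre is set by rhodium catalysis and the enolate is made separately. It sets out from 1 and comes back at 5.
  - Hayashi–Miyaura addition of K[CH2=C(CH3)BF3] to 1 with [Rh(cod)Cl]2 and (R)-BINAP in dioxane/H2O gives (3R)-2-methyl-3-(prop-1-en-2-yl)cyclohexan-1-one F11 as C2 epimers. This ligand antipode is the one that gives (R)-3-arylcyclohexanones from cyclohex-2-enone.
  - Thermodynamic silylation (Me3SiCl, NaI, Et3N, MeCN) gives the tetrasubstituted silyl enol ether F12.
  - MeLi in THF releases lithium enolate F13, which is allylated with 3 anti to the isopropenyl group to give 5.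

**Step 9.**
- What may go wrong: the hexavalent chromium reagent may attack the isopropenyl group (epoxidation, cleavage or abstraction of the C5 hydrogen), oxidise further at C6, or demethylate the electron-rich ring oxidatively.
- Fallback: the C7 oxygen is introduced by hydride abstraction without a metal-oxo reagent. It sets out from 18 and comes back at 19.
  - DDQ in CH2Cl2/H2O (pH 7 buffer) removes hydride from C7, and the benzylic cation is captured by water to give benzylic alcohol F14 as either C7 epimer.
  - Dess–Martin periodinane oxidises F14 to 19.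

**Step 12.**
- What may go wrong: removal of the oxirane hydrogen at C12 may be slow, and the amidine base may instead add to, or degrade, the ene-trione.
- Fallback: the epoxide is opened by hydroxide, the ester is sacrificed and then restored. It sets out from 21 and comes back at 22.
  - LiOH in THF/H2O at 0 °C opens the epoxide at C12, dehydration follows, and the ester is saponified in the same flask, giving hydroxyquinone acid F15.
  - MeI (1 equiv) and KHCO3 in DMF alkylate the carboxylate in preference to the delocalised, hindered hydroxyquinone anion and give 22.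

## Further compounds

F1 | step 4 | 3-isopropoxy-4-isopropylcyclobut-3-ene-1,2-dione | CC(C)OC1=C(C(C)C)C(=O)C1=O
F2 | step 4 | 4-hydroxy-3-isopropoxy-2-isopropyl-4-[(5S,6S)-6-allyl-6-methyl-5-(prop-1-en-2-yl)cyclohex-1-en-1-yl]cyclobut-2-en-1-one (carbinol epimers) | C=C(C)[C@@H]1CCC=C(C2(O)C(OC(C)C)=C(C(C)C)C2=O)[C@@]1(C)CC=C
F3 | step 4 | (5S,6S)-5-allyl-3-isopropoxy-5-methyl-2-(propan-2-yl)-6-(prop-1-en-2-yl)-5,6,7,8-tetrahydronaphthalene-1,4-diol | C=C(C)[C@@H]1CCc2c(O)c(C(C)C)c(OC(C)C)c(O)c2[C@@]1(C)CC=C
F4 | step 4 | 1,4-dimethyl ether of F3 | C=C(C)[C@@H]1CCc2c(OC)c(C(C)C)c(OC(C)C)c(OC)c2[C@@]1(C)CC=C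
F5 | step 4 | bis(3-methylbutan-2-yl)borane adduct at the terminal allyl carbon of F4 | C=C(C)[C@@H]1CCc2c(OC)c(C(C)C)c(OC(C)C)c(OC)c2[C@@]1(C)CCCB(C(C)C(C)C)C(C)C(C)C
F6 | step 4 | primary alcohol from F5 (12-isopropoxy analogue of 16) | C=C(C)[C@@H]1CCc2c(OC)c(C(C)C)c(OC(C)C)c(OC)c2[C@@]1(C)CCCO
F7 | step 4 | carboxylic acid from F6 (12-isopropoxy analogue of 17) | C=C(C)[C@@H]1CCc2c(OC)c(C(C)C)c(OC(C)C)c(OC)c2[C@@]1(C)CCC(=O)O
F8 | step 4 | methyl ester of F7 (12-isopropoxy analogue of 18) | C=C(C)[C@@H]1CCc2c(OC)c(C(C)C)c(OC(C)C)c(OC)c2[C@@]1(C)CCC(=O)OC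
F9 | step 4 | C7 ketone from F8 (12-isopropoxy analogue of 19) | C=C(C)[C@@H]1CC(=O)c2c(OC)c(C(C)C)c(OC(C)C)c(OC)c2[C@@]1(C)CCC(=O)OC
F10 | step 4 | 12-isopropyl ether of 22 | C=C(C)[C@@H]1CC(=O)C2=C(C(=O)C(OC(C)C)=C(C(C)C)C2=O)[C@@]1(C)CCC(=O)OC
F11 | step 1 | (3R)-2-methyl-3-(prop-1-en-2-yl)cyclohexan-1-one (C2 epimers) | C=C(C)[C@@H]1CCCC(=O)C1C
F12 | step 1 | trimethyl{[(3S)-2-methyl-3-(prop-1-en-2-yl)cyclohex-1-en-1-yl]oxy}silane | C=C(C)[C@@H]1CCCC(O[Si](C)(C)C)=C1C
F13 | step 1 | lithium (3S)-2-methyl-3-(prop-1-en-2-yl)cyclohex-1-en-1-olate | C=C(C)[C@@H]1CCCC(O[Li])=C1C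
F14 | step 9 | methyl 3-[(1S,2S)-4-hydroxy-5,8-dimethoxy-1-methyl-6-(propan-2-yl)-2-(prop-1-en-2-yl)-1,2,3,4-tetrahydronaphthalen-1-yl]propanoate (C4 epimers) | C=C(C)[C@@H]1CC(O)c2c(OC)c(C(C)C)cc(OC)c2[C@@]1(C)CCC(=O)OC
F15 | step 12 | 3-[(1S,2S)-7-hydroxy-1-methyl-4,5,8-trioxo-6-(propan-2-yl)-2-(prop-1-en-2-yl)-1,2,3,4,5,8-hexahydronaphthalen-1-yl]propanoic acid | C=C(C)[C@@H]1CC(=O)C2=C(C(=O)C(O)=C(C(C)C)C2=O)[C@@]1(C)CCC(=O)O
A1 | alternative 1 | (2S,3S)-2-allyl-2-methyl-3-(prop-1-en-2-yl)cyclohexan-1-one | C=C(C)[C@@H]1CCCC(=O)[C@@]1(C)CC=C
A2 | alternative 2 | ethyl 2-formyl-2-methyl-5-oxocyclohex-3-ene-1-carboxylate, formyl trans to ester | CCOC(=O)[C@@H]1CC(=O)C=C[C@@]1(C)C=O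
A3 | alternative 2 | ethyl (E)-3-methyl-4-oxobut-2-enoate | CCOC(=O)/C=C(C)/C=O
A4 | alternative 2 | (E)-3-(tert-butyldimethylsilyloxy)-N,N-dimethylbuta-1,3-dien-1-amine | CN(C)/C=C/C(=C)O[Si](C)(C)C(C)(C)C
A5 | alternative 3 | ring-C hydroquinone 12-isopropyl ether with C7 dioxolane and C3 tert-butyldimethylsilyl ether | C=C(C)[C@@H]1CC2(OCCO2)c3c(O)c(C(C)C)c(OC(C)C)c(O)c3[C@@]1(C)CCCO[Si](C)(C)C(C)(C)C
A6 | alternative 3 | 4-hydroxy-3-isopropoxy-2-isopropylcyclobut-2-en-1-one carrying at C4 the ring-B alkenyl group with C7 dioxolane and C3 silyl ether | C=C(C)[C@@H]1CC2(OCCO2)C=C(C3(O)C(OC(C)C)=C(C(C)C)C3=O)[C@@]1(C)CCCO[Si](C)(C)C(C)(C)C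
A7 | alternative 3 | 3-isopropoxy-4-isopropylcyclobut-3-ene-1,2-dione | CC(C)OC1=C(C(C)C)C(=O)C1=O
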